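The earlier runs and the new flask are simulated for an exercise, and the scatter is random.

I started at the foot of the curve.

| flask | J | time |
|---|---|---|
| Friday's | 100 mM |  |
| Monday's | 150 mM |  |
| Wednesday's | 20.0 mM | 21 h |

| run | time / h | [L] / mM |
|---|---|---|
| Friday's run | 1.2 | 5.4 |
| Friday's run | 3.6 | 24.2 |
| Friday's run | 6.9 | 45.6 |
| Friday's run | 11 | 63.9 |
| Friday's run | 16 | 78.1 |
| Friday's run | 21 | 87.5 |
| Monday's run | 1.2 | 8.7 |
| Monday's run | 3.6 | 36.8 |
| Monday's run | 6.9 | 68.5 |
| Monday's run | 11 | 97.2 |
| Monday's run | 16 | 118.3 |
| Monday's run | 21 | 130.5 |

(readings scatter by 0.3 mM)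

* reaction order in [J] at the outset, round the charge of the Friday's run, defined at two percent of the J turned into L (one fixed amount of L, the same in the runs compared)
* L in the Wednesday's run at 21 h, as a share of the J charged

- Overall: J -> L.
- Constant volume, constant temperature.
- An order is taken over about fifteen percent of the charge, up and down.

Friday's L rose at 4.50 mM h⁻¹ up to the first reading and at 7.83 mM h⁻¹ over the next stretch, so the slope grew at first, which is a slow start, an induction period. At 6.9 h the two runs stood at 45.6 % and 45.7 % of their charges, so I drew a single curve for the share made.

I treated the tail as the large thing and the start as a correction. Pooled over Friday and Monday, the share not yet L was 35.6 % at 11 h and 12.7 % at 21 h, which gave a decay constant k of 0.103 h⁻¹. Traced back to a share of one, this tail gave a lag τ of 0.969 h, the delay of the tail behind a plain exponential started at zero.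

For Wednesday's smaller charge I kept the same curve, so by my reckoning Wednesday's L at 21 h came to 87.3 % of its charge.

I took the lag to be one first-order delay; then L grows as t² early on, so at a fixed L the rate goes as the square root of the charge, giving order 0.5. The next term adds t/(6τ). By this estimate Friday's run came to the asked amount of L at about 0.614 h, so I committed to an order of 0.606.

The forecast, holding that “the bulk is first order in J”, gave an order of 0.68 (from 0.5 to 1), higher than my 0.606, and a Wednesday share of 87 % (from 83 % to 90 %).

Wednesday's flask gave L at 87.1 % of its charge at 21 h, and the order round Friday's charge came to 0.65.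

    J → G (0.09072 h⁻¹)
    G → L (1.076 h⁻¹)
    J → L (0.01098 h⁻¹)

At the fixed amount of L asked, Monday's rate stood at 1.3 times Friday's, for a charge 1.50 times as large. The lag gives one more landmark: by the tail's curve, L comes to half of the charge at τ + ln(2)/k, which is 7.70 h. Friday reached it at 7.69 h and Monday at 7.69 h.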